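Labels: rings A (prenylated arene), B (second arene), C (oxepine), D (dihydropyran), E (cyclobutane), F (cyclopentane); Cb is the oxygen-bearing enol ether carbon on ring B and Ca its alkene partner on ring A; C1' is the ring E CH on Ca, C2' the CH common to rings D, E and F, C3' the C(Me)–O carbon, C4' and C5' the CH2 groups, C6' the E/F fusion CH, C7' the CMe2 carbon.
Feature used: C3' is a tertiary carbinol β to C1', and C1' can be carried as a ketone until Ca is attached, so C1'(=O)–C2'–C3'(OH)Me is an aldol motif; ring E, with C7' between C1' and C6', is the gem-dimethylcyclobutane of the pinane skeleton.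
Cuts, in retrosynthetic order: O–Cb (ring D, enol ether back to a δ-hydroxy ketone); Ca–C1' (aldol condensation plus conjugate reduction) to a silylated prenyl dibenzoxepinone and a bicyclic cyclobutanone; C2'–C3' (ring F, intramolecular aldol) to a cyclobutanone with a 3-oxobutyl chain, traced to (+)-nopinone; in the arene half the aryl–prenyl bond, the Cb–ring B bond (ring C) and the diaryl ether.
Forward order: ring E is bought, ring F closes in step 5, rings A and B are joined by SNAr and ring C is closed by Friedel–Crafts acylation, the halves are united at Ca–C1' (steps 14 to 16), and ring D closes last (step 17).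
Stereochemistry: C6' is C5 of nopinone; C2' and C3' are set in the aldol closure (cis fusion enforced by the ring, hydroxyl cis to the C1' carbonyl); C1' is set by hydride delivery to the convex face in step 16.

Key step: step 5

Remark: commercial (1R,5S)-(+)-nopinone (the ozonolysis product of (−)-β-pinene) is assumed to be of high enantiomeric purity, since the whole absolute configuration rests on it; the C11 epimers and alkene isomers of 19 to 21 are carried as mixtures because these centres end up trigonal.

Step 1
Reactants: 1 (1R,5S)-(+)-nopinone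
Product: 2 (1R,6S)-7,7-dimethyl-2-oxabicyclo[4.1.1]octan-3-one
Conditions: mCPBA, CH2Cl2, rt
Reagents that add atoms: 3-chloroperoxybenzoic acid (mCPBA), O=C(OO)c1cccc(Cl)c1
Why: Baeyer–Villiger oxidation, in which the more substituted bridgehead carbon (the future C1') migrates with retention, so the new oxygen ends on the cyclobutane and C6' is untouched.

Step 2
Reactants: 2 (1R,6S)-7,7-dimethyl-2-oxabicyclo[4.1.1]octan-3-one
Product: 3 3-[(1S,3R)-3-hydroxy-2,2-dimethylcyclobutyl]-N-methoxy-N-methylpropanamide
Conditions: MeNH(OMe)·HCl, AlMe3, CH2Cl2, 0 °C → rt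
Reagents that add atoms: N,O-dimethylhydroxylamine hydrochloride, CNOC.Cl
Why: Weinreb aminolysis of the lactone by the aluminium amide formed in the flask should open the ring at the acyl carbon and free the cyclobutanol without touching either stereocentre.

Step 3
Reactants: 3 3-[(1S,3R)-3-hydroxy-2,2-dimethylcyclobutyl]-N-methoxy-N-methylpropanamide
Product: 4 4-[(1S,3R)-3-hydroxy-2,2-dimethylcyclobutyl]butan-2-one
Conditions: MeMgBr (3 equiv), THF, 0 °C
Reagents that add atoms: methylmagnesium bromide, C[Mg]Br
Why: Grignard addition to a Weinreb amide stops at the magnesium-chelated tetrahedral adduct, so the methyl ketone (C3' with its methyl group) is released only on work-up; the free hydroxyl merely consumes one equivalent as its alkoxide.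

Step 4
Reactants: 4 4-[(1S,3R)-3-hydroxy-2,2-dimethylcyclobutyl]butan-2-one
Product: 5 (3S)-2,2-dimethyl-3-(3-oxobutyl)cyclobutan-1-one
Conditions: Dess–Martin periodinane, CH2Cl2, rt
Reagents that add atoms: none
Why: Dess–Martin oxidation of the secondary cyclobutanol should give the C1' ketone under near-neutral conditions that do not start an aldol reaction of the 1,6-diketone.

Step 5
Reactants: 5 (3S)-2,2-dimethyl-3-(3-oxobutyl)cyclobutan-1-one
Product: 6 (1S,2R,5S)-2-hydroxy-2,6,6-trimethylbicyclo[3.2.0]heptan-7-one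
Conditions: KOt-Bu (0.3 equiv), t-BuOH/THF, 0 °C → rt, dilute
Reagents that add atoms: none
Why: Reversible base-catalysed intramolecular aldol addition: tert-butoxide forms the cyclobutanone enolate at C2', the only α-carbon of that ketone bearing hydrogen, and it adds to the side-chain methyl ketone to form C2'–C3'. The closest known reaction type is the cyclisation of 1,6-diketones to five-membered β-hydroxy ketones. Ring F closes in a 5-(enolexo)-exo-trig mode. C2' can only form with the new bond cis to the C6' tether, since a trans-fused bicyclo[3.2.0]heptane is out of reach, so its configuration follows from C6'; at C3' the potassium-bridged closed transition state holds the ketone oxygen next to the enolate oxygen, which places the hydroxyl cis to the C1' carbonyl and the methyl group on the convex face, and this hydrogen-bonded isomer should also be the thermodynamic one. The step needs selection among three enolates: those of the side-chain ketone can reach only the cyclobutanone carbonyl and would give a bridged bicyclo[2.1.1]hexanol or bicyclo[4.1.1]octanol, both strained, so under equilibrating conditions they revert and the material should collect in 6. Dehydration is not a drain, because the enone would need a double bond at the ring-fusion carbon of the four-membered ring, and C6' cannot epimerise because it is β to the carbonyl.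

Step 6
Reactants: 6 (1S,2R,5S)-2-hydroxy-2,6,6-trimethylbicyclo[3.2.0]heptan-7-one
Product: 7 (1S,2R,5S)-2,6,6-trimethyl-2-[(triethylsilyl)oxy]bicyclo[3.2.0]heptan-7-one
Conditions: TESOTf, 2,6-lutidine, CH2Cl2, −78 → 0 °C
Reagents that add atoms: triethylsilyl trifluoromethanesulfonate, CC[Si](CC)(CC)OS(=O)(=O)C(F)(F)F
Why: Silyl ether formation with a silyl triflate caps the tertiary alcohol, which blocks retro-aldol opening of ring F under the basic conditions of step 14 and later shields the concave face of C1'.

Step 7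
Reactants: 8 2-bromo-5-fluoroanisole
Product: 9 1-(5-bromo-2-fluoro-4-methoxyphenyl)ethan-1-one
Conditions: AcCl, AlCl3, CH2Cl2, 0 °C → rt
Reagents that add atoms: acetyl chloride, CC(=O)Cl
Why: Friedel–Crafts acylation should take place para to the methoxy group, the strongest director, which puts the acetyl group ortho to the fluorine that is to be displaced.

Step 8
Reactants: 9 1-(5-bromo-2-fluoro-4-methoxyphenyl)ethan-1-one; 10 3-methoxyphenol
Product: 11 1-[5-bromo-4-methoxy-2-(3-methoxyphenoxy)phenyl]ethan-1-one
Conditions: K2CO3, DMF, 110 °C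
Reagents that add atoms: none
Why: Nucleophilic aromatic substitution (SNAr): the phenoxide displaces the fluoride activated by the ortho acetyl group, while the bromide, meta to the carbonyl, is not activated and stays.

Step 9
Reactants: 11 1-[5-bromo-4-methoxy-2-(3-methoxyphenoxy)phenyl]ethan-1-one
Product: 13 2-[5-bromo-4-methoxy-2-(3-methoxyphenoxy)phenyl]acetic acid, via thiomorpholide 12 (not isolated)
Conditions: S8, morpholine, 130 °C; then KOH, EtOH/H2O, reflux; then HCl
Reagents that add atoms: potassium hydroxide, [K+].[OH-] (supplies the carboxyl oxygens of 13); sulfur, S1SSSSSSS1, and morpholine, C1COCCN1 (both present only in 12)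
Why: The Willgerodt–Kindler reaction moves the oxidised carbon to the chain end as the thiomorpholide, and alkaline hydrolysis then gives the arylacetic acid, the classical entry to 2-aryloxyphenylacetic acids.

Step 10
Reactants: 13 2-[5-bromo-4-methoxy-2-(3-methoxyphenoxy)phenyl]acetic acid
Product: 14 2-bromo-3,7-dimethoxydibenzo[b,f]oxepin-10(11H)-one
Conditions: P2O5/MeSO3H (Eaton's reagent), 50 °C
Reagents that add atoms: none
Why: Intramolecular Friedel–Crafts acylation closes the seven-membered ring C at the ring B carbon para to the methoxy group and ortho to the ether oxygen, the only uncrowded activated site the tethered acylium ion can reach.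

Step 11
Reactants: 14 2-bromo-3,7-dimethoxydibenzo[b,f]oxepin-10(11H)-one
Product: 15 2-bromo-3,7-dihydroxydibenzo[b,f]oxepin-10(11H)-one
Conditions: BBr3, CH2Cl2, −78 °C → rt
Reagents that add atoms: none
Why: Lewis acid cleavage of both aryl methyl ethers frees the phenols before the acid-sensitive prenyl group is introduced; the diaryl ether and the aryl bromide should be inert.

Step 12
Reactants: 15 2-bromo-3,7-dihydroxydibenzo[b,f]oxepin-10(11H)-one
Product: 16 2-bromo-3,7-bis[(tert-butyldimethylsilyl)oxy]dibenzo[b,f]oxepin-10(11H)-one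
Conditions: TBSCl, imidazole, DMF, rt
Reagents that add atoms: tert-butyldimethylsilyl chloride, CC(C)(C)[Si](C)(C)Cl
Why: Imidazole-promoted silylation of both phenols gives ethers that should survive amide base, hydride and mild acid and leave at the end with fluoride.

Step 13
Reactants: 16 2-bromo-3,7-bis[(tert-butyldimethylsilyl)oxy]dibenzo[b,f]oxepin-10(11H)-one
Product: 17 3,7-bis[(tert-butyldimethylsilyl)oxy]-2-(3-methylbut-2-en-1-yl)dibenzo[b,f]oxepin-10(11H)-one
Conditions: Bu3SnCH2CH=CMe2, Pd(PPh3)4, DMF, 100 °C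
Reagents that add atoms: tributyl(3-methylbut-2-en-1-yl)stannane, CCCC[Sn](CCCC)(CCCC)CC=C(C)C
Why: Stille coupling of the aryl bromide with the allylic stannane under neutral conditions should install the prenyl group, reductive elimination at the less substituted allyl terminus giving the linear isomer while silyl ethers and the enolisable ketone are spared.

Step 14
Reactants: 17 3,7-bis[(tert-butyldimethylsilyl)oxy]-2-(3-methylbut-2-en-1-yl)dibenzo[b,f]oxepin-10(11H)-one; 7 (1S,2R,5S)-2,6,6-trimethyl-2-[(triethylsilyl)oxy]bicyclo[3.2.0]heptan-7-one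
Product: 19 11-[(1R,2R,5S)-7-hydroxy-2,6,6-trimethyl-2-(triethylsilyloxy)bicyclo[3.2.0]heptan-7-yl]-3,7-bis(tert-butyldimethylsilyloxy)-2-(3-methylbut-2-en-1-yl)dibenzo[b,f]oxepin-10(11H)-one, via lithium enolate 18 (not isolated)
Conditions: LiN(SiMe3)2, THF, −78 °C; then 7, −78 → −40 °C
Reagents that add atoms: none
Why: Directed aldol addition: the preformed lithium enolate (Ca) should add to the strained, electrophilic cyclobutanone carbonyl (C1') from the convex face, relief of angle strain on rehybridisation holding the equilibrium on the side of the ketol; the carbinol and C11 centres formed here are erased in steps 15 to 17.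

Step 15
Reactants: 19 ketol of step 14
Product: 20 11-[(1R,2R,5S)-2,6,6-trimethyl-2-(triethylsilyloxy)bicyclo[3.2.0]heptan-7-ylidene]-3,7-bis(tert-butyldimethylsilyloxy)-2-(3-methylbut-2-en-1-yl)dibenzo[b,f]oxepin-10(11H)-one
Conditions: SOCl2, pyridine, CH2Cl2, −20 → 0 °C
Reagents that add atoms: none
Why: Dehydration of the tertiary β-hydroxy ketone through its chlorosulfite (base-induced β-elimination) removes the acidic C11 hydrogen, the only β-hydrogen whose loss gives a conjugated alkene; both alkene isomers serve equally.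

Step 16
Reactants: 20 enone of step 15
Product: 21 11-[(1R,2R,5S,7S)-2,6,6-trimethyl-2-(triethylsilyloxy)bicyclo[3.2.0]heptan-7-yl]-3,7-bis(tert-butyldimethylsilyloxy)-2-(3-methylbut-2-en-1-yl)dibenzo[b,f]oxepin-10(11H)-one
Conditions: LiBH(s-Bu)3, THF, −78 °C
Reagents that add atoms: none
Why: Conjugate (1,4-) reduction of an s-cis exocyclic alkylidene ketone with L-Selectride: hydride should reach the strained cyclobutylidene carbon C1' from the convex face, opposite the silyloxy-bearing cyclopentane, which sets C1' with Ca cis to the C3' oxygen; the extended enolate is protonated at C11 on work-up.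

Step 17
Reactants: 21 ketone of step 16
Product: 24 bis(tert-butyldimethylsilyl) ether of the target, via hydroxy ketone 22 (not isolated), via hemiketal 23 (not isolated)
Conditions: PPTS, MeOH, 40 °C; then toluene, 4 Å molecular sieves, 80 °C
Reagents that add atoms: none
Why: Cyclodehydration of a δ-hydroxy ketone: acid methanolysis frees the tertiary alcohol, which adds to the Cb ketone to give the six-membered hemiketal allowed by the cis relationship set in step 16, and acid-catalysed loss of water then gives the Cb=Ca enol ether of ring D in conjugation with both arenes.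

Step 18
Reactants: 24 bis(tert-butyldimethylsilyl) ether of the target
Product: 25 target compound CNP0185814.1
Conditions: TBAF, THF, 0 °C
Reagents that add atoms: none
Why: Fluoride desilylation of the two aryl silyl ethers under non-acidic conditions should leave the enol ether and the prenyl group intact.

Compound list
1 | (1R,5S)-(+)-nopinone (6,6-dimethylbicyclo[3.1.1]heptan-2-one) | O=C1CC[C@H]2C[C@@H]1C2(C)C | starting material
2 | (1R,6S)-7,7-dimethyl-2-oxabicyclo[4.1.1]octan-3-one | O=C1CC[C@H]2C[C@@H](O1)C2(C)C | intermediate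
3 | 3-[(1S,3R)-3-hydroxy-2,2-dimethylcyclobutyl]-N-methoxy-N-methylpropanamide | CON(C)C(=O)CC[C@H]1C[C@@H](O)C1(C)C | intermediate
4 | 4-[(1S,3R)-3-hydroxy-2,2-dimethylcyclobutyl]butan-2-one | CC(=O)CC[C@H]1C[C@@H](O)C1(C)C | intermediate
5 | (3S)-2,2-dimethyl-3-(3-oxobutyl)cyclobutan-1-one | CC(=O)CC[C@H]1CC(=O)C1(C)C | intermediate
6 | (1S,2R,5S)-2-hydroxy-2,6,6-trimethylbicyclo[3.2.0]heptan-7-one | O=C1[C@H]2[C@H](CC[C@@]2(C)O)C1(C)C | intermediate
7 | (1S,2R,5S)-2,6,6-trimethyl-2-[(triethylsilyl)oxy]bicyclo[3.2.0]heptan-7-one | O=C1[C@H]2[C@H](CC[C@@]2(C)O[Si](CC)(CC)CC)C1(C)C | intermediate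
8 | 2-bromo-5-fluoroanisole (1-bromo-4-fluoro-2-methoxybenzene) | COc1cc(F)ccc1Br | starting material
9 | 1-(5-bromo-2-fluoro-4-methoxyphenyl)ethan-1-one | CC(=O)c1cc(Br)c(OC)cc1F | intermediate
10 | 3-methoxyphenol | COc1cccc(O)c1 | starting material
11 | 1-[5-bromo-4-methoxy-2-(3-methoxyphenoxy)phenyl]ethan-1-one | CC(=O)c1cc(Br)c(OC)cc1Oc1cccc(OC)c1 | intermediate
12 | 2-[5-bromo-4-methoxy-2-(3-methoxyphenoxy)phenyl]-1-(morpholin-4-yl)ethane-1-thione | S=C(Cc1cc(Br)c(OC)cc1Oc1cccc(OC)c1)N1CCOCC1 | intermediate (not isolated)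
13 | 2-[5-bromo-4-methoxy-2-(3-methoxyphenoxy)phenyl]acetic acid | OC(=O)Cc1cc(Br)c(OC)cc1Oc1cccc(OC)c1 | intermediate
14 | 2-bromo-3,7-dimethoxydibenzo[b,f]oxepin-10(11H)-one | O=C1Cc2cc(Br)c(OC)cc2Oc2cc(OC)ccc21 | intermediate
15 | 2-bromo-3,7-dihydroxydibenzo[b,f]oxepin-10(11H)-one | O=C1Cc2cc(Br)c(O)cc2Oc2cc(O)ccc21 | intermediate
16 | 2-bromo-3,7-bis[(tert-butyldimethylsilyl)oxy]dibenzo[b,f]oxepin-10(11H)-one | O=C1Cc2cc(Br)c(O[Si](C)(C)C(C)(C)C)cc2Oc2cc(O[Si](C)(C)C(C)(C)C)ccc21 | intermediate
17 | 3,7-bis[(tert-butyldimethylsilyl)oxy]-2-(3-methylbut-2-en-1-yl)dibenzo[b,f]oxepin-10(11H)-one | O=C1Cc2cc(CC=C(C)C)c(O[Si](C)(C)C(C)(C)C)cc2Oc2cc(O[Si](C)(C)C(C)(C)C)ccc21 | intermediate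
18 | lithium 3,7-bis[(tert-butyldimethylsilyl)oxy]-2-(3-methylbut-2-en-1-yl)dibenzo[b,f]oxepin-10-olate | [Li+].[O-]C1=Cc2cc(CC=C(C)C)c(O[Si](C)(C)C(C)(C)C)cc2Oc2cc(O[Si](C)(C)C(C)(C)C)ccc21 | intermediate (not isolated)
19 | ketol: 17 bonded at C11 to C7 of the (1R,2R,5S)-7-hydroxy-2,6,6-trimethyl-2-(triethylsilyloxy)bicyclo[3.2.0]heptane unit; carbinol carbon and C11 left undefined (mixture) | O=C1C(C3(O)[C@H]4[C@H](CC[C@@]4(C)O[Si](CC)(CC)CC)C3(C)C)c2cc(CC=C(C)C)c(O[Si](C)(C)C(C)(C)C)cc2Oc2cc(O[Si](C)(C)C(C)(C)C)ccc21 | intermediate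
20 | enone: C11 of 17 doubly bonded to C7 of the (1R,2R,5S)-2,6,6-trimethyl-2-(triethylsilyloxy)bicyclo[3.2.0]heptane unit; alkene isomers not separated | O=C1C(=C3[C@H]4[C@H](CC[C@@]4(C)O[Si](CC)(CC)CC)C3(C)C)c2cc(CC=C(C)C)c(O[Si](C)(C)C(C)(C)C)cc2Oc2cc(O[Si](C)(C)C(C)(C)C)ccc21 | intermediate
21 | ketone: 17 bearing at C11 the (1R,2R,5S,7S)-2,6,6-trimethyl-2-(triethylsilyloxy)bicyclo[3.2.0]heptan-7-yl group; C11 epimers | O=C1C([C@@H]3[C@H]4[C@H](CC[C@@]4(C)O[Si](CC)(CC)CC)C3(C)C)c2cc(CC=C(C)C)c(O[Si](C)(C)C(C)(C)C)cc2Oc2cc(O[Si](C)(C)C(C)(C)C)ccc21 | intermediate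
22 | hydroxy ketone: 21 with the triethylsilyl group replaced by hydrogen | O=C1C([C@@H]3[C@H]4[C@H](CC[C@@]4(C)O)C3(C)C)c2cc(CC=C(C)C)c(O[Si](C)(C)C(C)(C)C)cc2Oc2cc(O[Si](C)(C)C(C)(C)C)ccc21 | intermediate (not isolated)
23 | cyclic hemiketal of 22: C3' oxygen bonded to Cb, which also carries OH; Ca carries H | CC(C)=CCc1cc2c(cc1O[Si](C)(C)C(C)(C)C)Oc1cc(O[Si](C)(C)C(C)(C)C)ccc1C1(O)C2[C@@H]2[C@H]3[C@H](CC[C@@]3(C)O1)C2(C)C | intermediate (not isolated)
24 | bis(tert-butyldimethylsilyl) ether of the target (both phenols silylated, rings A to F complete) | CC(C)=CCc1cc2c(cc1O[Si](C)(C)C(C)(C)C)Oc1cc(O[Si](C)(C)C(C)(C)C)ccc1C1=C2[C@@H]2[C@H]3[C@H](CC[C@@]3(C)O1)C2(C)C | intermediate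
25 | CNP0185814.1: 3,7-dihydroxy-2-prenyldibenzo[b,f]oxepine fused at Cb=Ca to dihydropyran ring D, with cyclobutane E and cyclopentane F; configuration 1'R,2'R,3'R,6'S in the labels above | CC(C)=CCc1cc2c(cc1O)Oc1cc(O)ccc1C1=C2[C@@H]2[C@H]3[C@H](CC[C@@]3(C)O1)C2(C)C | target

Total step count: 18. Longest linear sequence: 12 steps (8 to 25 through steps 7 to 18); the cyclobutane branch (1 to 7) has 6 steps before the union.

Steps most likely to fail

Step 14. The hindered enolate may add only slowly to the cyclobutanone flanked by C7' and C2', or the adduct may revert by retro-aldol cleavage on warming, so that both ketones are returned. The fallback sets out from 17 and 7. Enolate 18 is quenched with Me3SiCl to give the trimethylsilyl enol ether 3,7-bis[(tert-butyldimethylsilyl)oxy]-2-(3-methylbut-2-en-1-yl)-10-[(trimethylsilyl)oxy]dibenzo[b,f]oxepine F1. F1 and 7 are then combined with BF3·OEt2 in CH2Cl2 at −78 °C (Mukaiyama aldol addition). Lewis acid activation of the cyclobutanone and irreversible loss of the silyl group replace the reversible enolate equilibrium. The route is rejoined at 19.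

Step 16. Hydride may attack the carbonyl carbon instead of C1', may be slowed by the fully substituted β-carbon, or may reach C1' with insufficient face discrimination. The fallback sets out from 16 and 7 and postpones the prenyl group so that catalytic hydrogenation can be used. Bromide 16 is deprotonated as in step 14 to its lithium enolate F2 and added to 7 to give the bromo ketol F3 (the 2-bromo analogue of 19). Dehydration as in step 15 gives the bromo enone F4. With no prenyl alkene present, the tetrasubstituted double bond is hydrogenated with H2 and [Ir(cod)(PCy3)(py)]PF6 in CH2Cl2. The catalyst has to bind a whole alkene face and should therefore take only the convex one, giving the bromo ketone F5 (the 2-bromo analogue of 21). Stille coupling as in step 13 then installs the prenyl group, and the route is rejoined at 21.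

Step 15. Activation of the tertiary hydroxyl, which sits on the concave face next to the silyl ether, may be slow, leaving time for retro-aldol cleavage or for chloride substitution. The fallback sets out from 17 and 7 and never liberates the ketol. After the addition of enolate 18 to 7 at −78 °C, the lithium alkoxide of the ketol F6 is acylated in the same flask with trifluoroacetic anhydride to give the β-trifluoroacetoxy ketone F7. DBU in CH2Cl2 at 0 °C then induces E1cB elimination of trifluoroacetate. The route is rejoined at 20.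

Further compounds
F1 | step 14 | 3,7-bis[(tert-butyldimethylsilyl)oxy]-2-(3-methylbut-2-en-1-yl)-10-[(trimethylsilyl)oxy]dibenzo[b,f]oxepine | C[Si](C)(C)OC1=Cc2cc(CC=C(C)C)c(O[Si](C)(C)C(C)(C)C)cc2Oc2cc(O[Si](C)(C)C(C)(C)C)ccc21
F2 | step 16 | lithium 2-bromo-3,7-bis[(tert-butyldimethylsilyl)oxy]dibenzo[b,f]oxepin-10-olate | [Li+].[O-]C1=Cc2cc(Br)c(O[Si](C)(C)C(C)(C)C)cc2Oc2cc(O[Si](C)(C)C(C)(C)C)ccc21
F3 | step 16 | bromo ketol (19 with bromine in place of the prenyl group) | O=C1C(C3(O)[C@H]4[C@H](CC[C@@]4(C)O[Si](CC)(CC)CC)C3(C)C)c2cc(Br)c(O[Si](C)(C)C(C)(C)C)cc2Oc2cc(O[Si](C)(C)C(C)(C)C)ccc21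
F4 | step 16 | bromo enone (20 with bromine in place of the prenyl group) | O=C1C(=C3[C@H]4[C@H](CC[C@@]4(C)O[Si](CC)(CC)CC)C3(C)C)c2cc(Br)c(O[Si](C)(C)C(C)(C)C)cc2Oc2cc(O[Si](C)(C)C(C)(C)C)ccc21
F5 | step 16 | bromo ketone (21 with bromine in place of the prenyl group) | O=C1C([C@@H]3[C@H]4[C@H](CC[C@@]4(C)O[Si](CC)(CC)CC)C3(C)C)c2cc(Br)c(O[Si](C)(C)C(C)(C)C)cc2Oc2cc(O[Si](C)(C)C(C)(C)C)ccc21
F6 | step 15 | lithium alkoxide of ketol 19 | O=C1C(C3([O-])[C@H]4[C@H](CC[C@@]4(C)O[Si](CC)(CC)CC)C3(C)C)c2cc(CC=C(C)C)c(O[Si](C)(C)C(C)(C)C)cc2Oc2cc(O[Si](C)(C)C(C)(C)C)ccc21.[Li+]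
F7 | step 15 | trifluoroacetate of ketol 19 | O=C1C(C3(OC(=O)C(F)(F)F)[C@H]4[C@H](CC[C@@]4(C)O[Si](CC)(CC)CC)C3(C)C)c2cc(CC=C(C)C)c(O[Si](C)(C)C(C)(C)C)cc2Oc2cc(O[Si](C)(C)C(C)(C)C)ccc21
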